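**Retrosynthetic overview**
1. Target 21 (benzo[7]annulene numbering; ring A = cyclohexenone C1–C4/C4a/C9a, ring B = cycloheptene C4a/C5–C9/C9a) ⇐ desilylation and C2 oxidation of bis-angelate 19 ⇐ double angeloylation of bicyclic diol 17.
2. 17 ⇐ triene diol 16 by closing ring B at the C8=C9 double bond: ring-closing metathesis of the C7 vinyl carbinol with the isopropenyl group on C9a.
3. Enabling feature: ring A with its C3 methyl, its C2 oxygen and the C9a–C9(CH3)=CH2 isopropenyl group is the intact skeleton of (S)-carvone, so C9 and its methyl are bought, the extra CH2 leaves as ethylene, and the C7 oxygen makes the other partner an allylic vinyl carbinol.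
4. 16 ⇐ aldehyde 13 by reagent-controlled (Z)-γ-alkoxyallylboration (C6, C7 and the vinyl group in one step); 13 ⇐ tertiary allylic isobutyrate 8 by Ireland–Claisen rearrangement (C4a–C5 bond, quaternary C5, C4a cis to C9a by chirality transfer).
5. 8 ⇐ (S)-carvone 1 through cis-carveol, hydroxyl-directed epoxidation and selenium-mediated epoxide-to-allylic-alcohol transposition; ring order: ring A bought, ring B formed in step 11.

Key step: step 11

Assumption: the facial preference of the diisopinocampheylborane reagent towards the α-quaternary aldehyde 13 is taken to be that of the parent allyl and crotyl reagents; target atom numbers are used for all intermediates.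

Step 1
Reactants: 1 (S)-(+)-carvone
Product: 2 (1S,5S)-2-methyl-5-(prop-1-en-2-yl)cyclohex-2-en-1-ol (cis-carveol)
Conditions: NaBH4, CeCl3·7H2O, MeOH, −20 °C
Reagents that add atoms: none
Why: Luche 1,2-reduction, in which axial hydride delivery to the cerium-activated enone with an equatorial isopropenyl group should give the equatorial C2 alcohol cis to the isopropenyl group (substrate control from C9a).

Step 2
Reactants: 2 cis-carveol
Product: 3 (1S,2S,4R,6R)-1-methyl-4-(prop-1-en-2-yl)-7-oxabicyclo[4.1.0]heptan-2-ol (hydroxyl, epoxide oxygen and isopropenyl on one face)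
Conditions: VO(acac)2 (cat.), t-BuOOH, toluene, 0 °C → rt
Reagents that add atoms: tert-butyl hydroperoxide, CC(C)(C)OO
Why: Hydroxyl-directed vanadium-catalysed epoxidation, in which the vanadium-bound allylic alkoxide delivers the peroxide oxygen to its own face, should set C3 and C4 syn to the hydroxyl and leave the isolated isopropenyl olefin untouched.

Step 3
Reactants: 3 epoxy alcohol
Product: 4 tert-butyldimethyl{[(1R,2S,4S,6R)-1-methyl-4-(prop-1-en-2-yl)-7-oxabicyclo[4.1.0]heptan-2-yl]oxy}silane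
Conditions: TBSCl, imidazole, DMF, rt
Reagents that add atoms: tert-butyldimethylsilyl chloride, CC(C)(C)[Si](C)(C)Cl
Why: Standard silylation of the secondary alcohol masks the C2 oxygen for the enolate, hydride and metathesis steps and creates no stereocenter.

Step 4
Reactants: 4 epoxy silyl ether
Product: 7 (1R,4R,6S)-6-[(tert-butyldimethylsilyl)oxy]-1-methyl-4-(prop-1-en-2-yl)cyclohex-2-en-1-ol (tertiary hydroxyl, silyloxy and isopropenyl all cis), via hydroxy selenide 5 (not isolated), via selenoxide 6 (not isolated)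
Conditions: (PhSe)2, NaBH4, EtOH, 80 °C; then THF, 30% H2O2, 0 °C → rt
Reagents that add atoms: none
Why: Selenium-mediated epoxide-to-allylic-alcohol transposition, in which benzeneselenolate opens the epoxide at the secondary carbon C4 with inversion (trans-diaxial) and the selenoxide undergoes syn-elimination towards C4a, the only carbon bearing a β-hydrogen, so the C3–O configuration from step 2 is kept.

Step 5
Reactants: 7 tertiary allylic alcohol
Product: 8 (1R,4R,6S)-6-[(tert-butyldimethylsilyl)oxy]-1-methyl-4-(prop-1-en-2-yl)cyclohex-2-en-1-yl 2-methylpropanoate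
Conditions: (i-PrCO)2O, DMAP, Et3N, CH2Cl2, 40 °C
Reagents that add atoms: isobutyric anhydride, CC(C)C(=O)OC(=O)C(C)C
Why: DMAP-catalysed acylation of the tertiary alcohol under non-alkoxide conditions should avoid silyl migration and installs the isobutyrate that carries C5, its two methyls and C6 without touching a stereocenter.

Step 6
Reactants: 8 tertiary allylic isobutyrate
Product: 11 2-{(1S,4S,6R)-4-[(tert-butyldimethylsilyl)oxy]-3-methyl-6-(prop-1-en-2-yl)cyclohex-2-en-1-yl}-2-methylpropanoic acid, via silyl ketene acetal 9 (not isolated), via trimethylsilyl ester 10 (not isolated)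
Conditions: LiN(i-Pr)2, Me3SiCl, Et3N, THF, −78 °C → 60 °C; then 1 M HCl
Reagents that add atoms: none
Why: Ireland–Claisen rearrangement, whose suprafacial [3,3] shift across C3–C4–C4a should form the C4a–C5 bond on the face that carried the C3 oxygen, setting C4a cis to the isopropenyl group and creating the quaternary C5 by chirality transfer from a conformer with axial C3–O and equatorial methyl, silyloxy and isopropenyl groups.

Step 7
Reactants: 11 acid
Product: 12 2-{(1S,4S,6R)-4-[(tert-butyldimethylsilyl)oxy]-3-methyl-6-(prop-1-en-2-yl)cyclohex-2-en-1-yl}-2-methylpropan-1-ol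
Conditions: LiAlH4, THF, 0 °C → 40 °C
Reagents that add atoms: none
Why: Hydride reduction of the hindered carboxylic acid to the neopentyl-type alcohol should leave the silyl ether and the olefins intact and touches no stereocenter.

Step 8
Reactants: 12 primary alcohol
Product: 13 2-{(1S,4S,6R)-4-[(tert-butyldimethylsilyl)oxy]-3-methyl-6-(prop-1-en-2-yl)cyclohex-2-en-1-yl}-2-methylpropanal
Conditions: Dess–Martin periodinane, CH2Cl2, rt
Reagents that add atoms: none
Why: Dess–Martin oxidation gives the C6 aldehyde, which has no α-hydrogen and therefore cannot epimerise or enolise.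

Step 9
Reactants: 13 aldehyde
Product: 15 (3R,4R)-2-{(1S,4S,6R)-4-[(tert-butyldimethylsilyl)oxy]-3-methyl-6-(prop-1-en-2-yl)cyclohex-2-en-1-yl}-4-(methoxymethoxy)-2-methylhex-5-en-3-ol, via borinate 14 (not isolated)
Conditions: allyl methoxymethyl ether, s-BuLi, THF, −78 °C; (−)-Ipc2BOMe [from (+)-α-pinene]; BF3·OEt2; then 13, −78 °C → rt; NaOH, H2O2
Reagents that add atoms: [(Z)-3-(methoxymethoxy)prop-2-en-1-yl]bis[(1R,2S,3R,5R)-isopinocampheyl]borane (generated in the flask from allyl methoxymethyl ether), COCO/C=C\CB([C@@H]1C[C@@H]2C[C@H]([C@H]1C)C2(C)C)[C@@H]1C[C@@H]2C[C@H]([C@H]1C)C2(C)C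
Why: Brown (Z)-γ-alkoxyallylboration through a chair Zimmerman–Traxler transition state, in which the Z geometry should give the syn C6/C7 relationship and the isopinocampheyl groups should direct attack to the Si face of the aldehyde, setting (6R,7R) by reagent control and installing the C8 vinyl group.

Step 10
Reactants: 15 mono-MOM ether
Product: 16 (3R,4R)-2-{(1S,4S,6R)-4-[(tert-butyldimethylsilyl)oxy]-3-methyl-6-(prop-1-en-2-yl)cyclohex-2-en-1-yl}-2-methylhex-5-ene-3,4-diol
Conditions: ZnBr2, n-PrSH, CH2Cl2, 0 °C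
Reagents that add atoms: none
Why: Lewis-acid-assisted thiolysis of the methoxymethyl acetal should free the C7 hydroxyl while sparing the allylic silyl ether and the olefins and avoiding the cyclic formaldehyde acetal that protic acid could form from the 1,2-diol, with no stereocenter affected.

Step 11
Reactants: 16 triene diol
Product: 17 (2S,4aS,6R,7R,9aR)-2-[(tert-butyldimethylsilyl)oxy]-3,5,5,9-tetramethyl-2,4a,5,6,7,9a-hexahydro-1H-benzo[7]annulene-6,7-diol
Conditions: second-generation Hoveyda–Grubbs catalyst [RuCl2(=CH-C6H4-2-O-i-Pr)(H2IMes)] (10 mol%), 1,4-benzoquinone (20 mol%), toluene (2 mM), 80 °C, Ar sparge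
Reagents that add atoms: none
Why: Ring-closing olefin metathesis: the ruthenium alkylidene should load onto the monosubstituted C8 vinyl group next to the free C7 hydroxyl, add across the 1,1-disubstituted isopropenyl olefin on C9a in an intramolecular [2+2] step and cyclorevert to the C8=C9 double bond with loss of ethylene. The closest known reaction type is the metathesis closure of trisubstituted cycloheptenes from dienes in which a carvone-derived isopropenyl group is one partner. Ring B is closed by joining the olefinic termini of the C9a and C4a substituents into a seven-membered carbocycle whose new endocyclic olefin can only be Z. No stereocenter is formed, and C4a, C6, C7 and C9a are carried through unchanged. The step needs ring closure to win over oligomerisation and the ring A olefin to stay out of the reaction: the cis arrangement of the two side chains on ring A and the gem-dimethyl group at C5 hold the reacting olefins together, high dilution and ethylene removal favour closure, and the C3=C4 olefin is trisubstituted and flanked by the silyloxy carbon and C4a. 1,4-Benzoquinone is added to suppress hydride-induced isomerisation of the allylic alcohol.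

Step 12
Reactants: 17 bicyclic diol
Product: 19 (2S,4aS,6R,7R,9aR)-2-[(tert-butyldimethylsilyl)oxy]-3,5,5,9-tetramethyl-2,4a,5,6,7,9a-hexahydro-1H-benzo[7]annulene-6,7-diyl bis[(2Z)-2-methylbut-2-enoate], via 7-monoangelate 18 (not isolated)
Conditions: angelic acid, 2,4,6-trichlorobenzoyl chloride, Et3N, toluene, rt; then 17, 80 °C
Reagents that add atoms: angelic acid [(2Z)-2-methylbut-2-enoic acid], C/C=C(/C)C(=O)O
Why: Mixed-anhydride (Yamaguchi-type) acylation run without a nucleophilic amine catalyst should esterify both hydroxyls, the allylic C7 first and the hindered C6 second, while keeping the Z geometry of the angelate and leaving the carbinol stereocenters unchanged.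

Step 13
Reactants: 19 silyl ether bis-angelate
Product: 20 (2S,4aS,6R,7R,9aR)-2-hydroxy-3,5,5,9-tetramethyl-2,4a,5,6,7,9a-hexahydro-1H-benzo[7]annulene-6,7-diyl bis[(2Z)-2-methylbut-2-enoate]
Conditions: HF·pyridine, pyridine, THF, 0 °C → rt
Reagents that add atoms: none
Why: Buffered fluoride desilylation should free the C2 allylic alcohol without acyl migration, ester cleavage or angelate isomerisation.

Step 14
Reactants: 20 allylic alcohol
Product: 21 (4aS,6R,7R,9aR)-3,5,5,9-tetramethyl-2-oxo-2,4a,5,6,7,9a-hexahydro-1H-benzo[7]annulene-6,7-diyl bis[(2Z)-2-methylbut-2-enoate] (target)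
Conditions: Dess–Martin periodinane, CH2Cl2, 0 °C → rt
Reagents that add atoms: none
Why: Dess–Martin oxidation of the secondary allylic alcohol gives the C2 enone under near-neutral conditions that should not epimerise the vinylogous C4a centre, and it removes the temporary C2 stereocenter.

**Compound list**
1 | (S)-(+)-carvone | C=C(C)[C@@H]1CC(=O)C(C)=CC1 | starting material
2 | (1S,5S)-2-methyl-5-(prop-1-en-2-yl)cyclohex-2-en-1-ol (cis-carveol) | C=C(C)[C@@H]1C[C@H](O)C(C)=CC1 | intermediate
3 | (1S,2S,4R,6R)-1-methyl-4-(prop-1-en-2-yl)-7-oxabicyclo[4.1.0]heptan-2-ol | C=C(C)[C@@H]1C[C@H](O)[C@]2(C)O[C@@H]2C1 | intermediate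
4 | tert-butyldimethyl{[(1R,2S,4S,6R)-1-methyl-4-(prop-1-en-2-yl)-7-oxabicyclo[4.1.0]heptan-2-yl]oxy}silane | C=C(C)[C@@H]1C[C@H](O[Si](C)(C)C(C)(C)C)[C@]2(C)O[C@@H]2C1 | intermediate
5 | (1S,2S,4R,6S)-2-[(tert-butyldimethylsilyl)oxy]-1-methyl-6-(phenylselanyl)-4-(prop-1-en-2-yl)cyclohexan-1-ol | C=C(C)[C@@H]1C[C@H](O[Si](C)(C)C(C)(C)C)[C@](C)(O)[C@@H]([Se]c2ccccc2)C1 | intermediate
6 | selenoxide of 5 (selenium configuration undefined) | C=C(C)[C@@H]1C[C@H](O[Si](C)(C)C(C)(C)C)[C@](C)(O)[C@@H]([Se](=O)c2ccccc2)C1 | intermediate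
7 | (1R,4R,6S)-6-[(tert-butyldimethylsilyl)oxy]-1-methyl-4-(prop-1-en-2-yl)cyclohex-2-en-1-ol | C=C(C)[C@@H]1C[C@H](O[Si](C)(C)C(C)(C)C)[C@](C)(O)C=C1 | intermediate
8 | (1R,4R,6S)-6-[(tert-butyldimethylsilyl)oxy]-1-methyl-4-(prop-1-en-2-yl)cyclohex-2-en-1-yl 2-methylpropanoate | C=C(C)[C@@H]1C[C@H](O[Si](C)(C)C(C)(C)C)[C@](C)(OC(=O)C(C)C)C=C1 | intermediate
9 | trimethylsilyl ketene acetal of 8 | C=C(C)[C@@H]1C[C@H](O[Si](C)(C)C(C)(C)C)[C@](C)(OC(O[Si](C)(C)C)=C(C)C)C=C1 | intermediate
10 | trimethylsilyl ester of 11 | C=C(C)[C@@H]1C[C@H](O[Si](C)(C)C(C)(C)C)C(C)=C[C@@H]1C(C)(C)C(=O)O[Si](C)(C)C | intermediate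
11 | 2-{(1S,4S,6R)-4-[(tert-butyldimethylsilyl)oxy]-3-methyl-6-(prop-1-en-2-yl)cyclohex-2-en-1-yl}-2-methylpropanoic acid | C=C(C)[C@@H]1C[C@H](O[Si](C)(C)C(C)(C)C)C(C)=C[C@@H]1C(C)(C)C(=O)O | intermediate
12 | 2-{(1S,4S,6R)-4-[(tert-butyldimethylsilyl)oxy]-3-methyl-6-(prop-1-en-2-yl)cyclohex-2-en-1-yl}-2-methylpropan-1-ol | C=C(C)[C@@H]1C[C@H](O[Si](C)(C)C(C)(C)C)C(C)=C[C@@H]1C(C)(C)CO | intermediate
13 | 2-{(1S,4S,6R)-4-[(tert-butyldimethylsilyl)oxy]-3-methyl-6-(prop-1-en-2-yl)cyclohex-2-en-1-yl}-2-methylpropanal | C=C(C)[C@@H]1C[C@H](O[Si](C)(C)C(C)(C)C)C(C)=C[C@@H]1C(C)(C)C=O | intermediate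
14 | O-diisopinocampheylboryl derivative (borinate) of 15 | C=C(C)[C@@H]1C[C@H](O[Si](C)(C)C(C)(C)C)C(C)=C[C@@H]1C(C)(C)[C@@H](OB([C@@H]2C[C@@H]3C[C@H]([C@H]2C)C3(C)C)[C@@H]2C[C@@H]3C[C@H]([C@H]2C)C3(C)C)[C@H](OCOC)C=C | intermediate
15 | (3R,4R)-2-{(1S,4S,6R)-4-[(tert-butyldimethylsilyl)oxy]-3-methyl-6-(prop-1-en-2-yl)cyclohex-2-en-1-yl}-4-(methoxymethoxy)-2-methylhex-5-en-3-ol | C=C(C)[C@@H]1C[C@H](O[Si](C)(C)C(C)(C)C)C(C)=C[C@@H]1C(C)(C)[C@@H](O)[C@H](OCOC)C=C | intermediate
16 | (3R,4R)-2-{(1S,4S,6R)-4-[(tert-butyldimethylsilyl)oxy]-3-methyl-6-(prop-1-en-2-yl)cyclohex-2-en-1-yl}-2-methylhex-5-ene-3,4-diol | C=C(C)[C@@H]1C[C@H](O[Si](C)(C)C(C)(C)C)C(C)=C[C@@H]1C(C)(C)[C@@H](O)[C@H](O)C=C | intermediate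
17 | (2S,4aS,6R,7R,9aR)-2-[(tert-butyldimethylsilyl)oxy]-3,5,5,9-tetramethyl-2,4a,5,6,7,9a-hexahydro-1H-benzo[7]annulene-6,7-diol | O[C@@H]1C=C(C)[C@@H]2C[C@H](O[Si](C)(C)C(C)(C)C)C(C)=C[C@@H]2C(C)(C)[C@H]1O | intermediate
18 | 7-O-[(2Z)-2-methylbut-2-enoyl] derivative of 17 (C6 hydroxyl free) | C/C=C(/C)C(=O)O[C@@H]1C=C(C)[C@@H]2C[C@H](O[Si](C)(C)C(C)(C)C)C(C)=C[C@@H]2C(C)(C)[C@H]1O | intermediate
19 | (2S,4aS,6R,7R,9aR)-2-[(tert-butyldimethylsilyl)oxy]-3,5,5,9-tetramethyl-2,4a,5,6,7,9a-hexahydro-1H-benzo[7]annulene-6,7-diyl bis[(2Z)-2-methylbut-2-enoate] | C/C=C(/C)C(=O)O[C@@H]1C=C(C)[C@@H]2C[C@H](O[Si](C)(C)C(C)(C)C)C(C)=C[C@@H]2C(C)(C)[C@H]1OC(=O)/C(C)=C\C | intermediate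
20 | (2S,4aS,6R,7R,9aR)-2-hydroxy-3,5,5,9-tetramethyl-2,4a,5,6,7,9a-hexahydro-1H-benzo[7]annulene-6,7-diyl bis[(2Z)-2-methylbut-2-enoate] | C/C=C(/C)C(=O)O[C@@H]1C=C(C)[C@@H]2C[C@H](O)C(C)=C[C@@H]2C(C)(C)[C@H]1OC(=O)/C(C)=C\C | intermediate
21 | (4aS,6R,7R,9aR)-3,5,5,9-tetramethyl-2-oxo-2,4a,5,6,7,9a-hexahydro-1H-benzo[7]annulene-6,7-diyl bis[(2Z)-2-methylbut-2-enoate] | C/C=C(/C)C(=O)O[C@@H]1C=C(C)[C@@H]2CC(=O)C(C)=C[C@@H]2C(C)(C)[C@H]1OC(=O)/C(C)=C\C | target

**Step count and risks**
Total steps: 14. Longest linear sequence: 14 (fully linear from 1).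

Steps most likely to fail:

Step 6 (Ireland–Claisen). Enolisation of the hindered α-branched ester may be slow, and on warming the tertiary allylic ester may ionise or eliminate before the [3,3] shift. The fallback sets out from 8 and replaces the rearrangement by a palladium-catalysed allylic alkylation: Pd(PPh3)4 (zerovalent palladium), 1-methoxy-2-methyl-1-(trimethylsilyloxy)prop-1-ene, THF, 60 °C. Ionisation anti to the isobutyrate and outer-sphere attack anti to palladium at the less substituted terminus C4a should give, with net retention (C5 cis to the isopropenyl group), the methyl ester F1. LiAlH4 reduction of F1 under the conditions of step 7 comes back to the route at 12.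

Step 12 (double angeloylation). Acylation of the neopentyl-type C6 hydroxyl may stay incomplete, and forcing conditions may isomerise the Z-angelate to the E-tiglate. The fallback sets out from 17 and builds the olefins on the molecule. Both hydroxyls are esterified with the small 2-[bis(2,2,2-trifluoroethoxy)phosphoryl]propanoic acid (DCC, DMAP, CH2Cl2) to give the bis(phosphonopropanoate) F2. A double Still–Gennari olefination with acetaldehyde [KN(SiMe3)2, 18-crown-6, THF, −78 °C] should then form both (Z)-2-methylbut-2-enoates and comes back to the route at 19.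

Step 11 (ring-closing metathesis). Intermolecular metathesis of the vinyl groups (oligomerisation) and catalyst decay may outrun closure onto the 1,1-disubstituted olefin. The fallback sets out from 16 and makes the same C8=C9 bond by reductive carbonyl coupling. The diol is tied up as the acetonide F3 (2,2-dimethoxypropane, PPTS, CH2Cl2). Lemieux–Johnson cleavage of the two terminal olefins (OsO4 cat., NaIO4, 2,6-lutidine, dioxane–water; the hindered ring A olefin is expected to survive) gives the keto aldehyde F4. Intramolecular McMurry coupling with low-valent titanium [TiCl3(DME)1.5, Zn–Cu couple, DME, reflux, high dilution] should give the bicyclic acetonide F5. Acetonide methanolysis (PPTS, MeOH) comes back to the route at 17.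

Further compounds
F1 | step 6 | methyl 2-{(1S,4S,6R)-4-[(tert-butyldimethylsilyl)oxy]-3-methyl-6-(prop-1-en-2-yl)cyclohex-2-en-1-yl}-2-methylpropanoate | C=C(C)[C@@H]1C[C@H](O[Si](C)(C)C(C)(C)C)C(C)=C[C@@H]1C(C)(C)C(=O)OC
F2 | step 12 | 6,7-bis{2-[bis(2,2,2-trifluoroethoxy)phosphoryl]propanoate} of 17 (phosphonate α-carbons undefined) | CC(C(=O)O[C@@H]1C=C(C)[C@@H]2C[C@H](O[Si](C)(C)C(C)(C)C)C(C)=C[C@@H]2C(C)(C)[C@H]1OC(=O)C(C)P(=O)(OCC(F)(F)F)OCC(F)(F)F)P(=O)(OCC(F)(F)F)OCC(F)(F)F
F3 | step 11 | acetonide of 16 [(4R,5R)-2,2-dimethyl-1,3-dioxolane with the vinyl group on C5 and the ring A–CMe2 group on C4] | C=C(C)[C@@H]1C[C@H](O[Si](C)(C)C(C)(C)C)C(C)=C[C@@H]1C(C)(C)[C@H]1OC(C)(C)O[C@@H]1C=C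
F4 | step 11 | keto aldehyde from F3 (acetyl on C9a and formyl on the dioxolane in place of isopropenyl and vinyl) | CC(=O)[C@@H]1C[C@H](O[Si](C)(C)C(C)(C)C)C(C)=C[C@@H]1C(C)(C)[C@H]1OC(C)(C)O[C@@H]1C=O
F5 | step 11 | 6,7-O-isopropylidene derivative (acetonide) of 17 | O1[C@@H]2C=C(C)[C@@H]3C[C@H](O[Si](C)(C)C(C)(C)C)C(C)=C[C@@H]3C(C)(C)[C@H]2OC1(C)C
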